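**Plan**

- Retrosynthesis: both CH2OH groups go back to ethyl esters; the ring A C5–vinyl bond is cut (Heck); the C2–C3 bond of the dihydrofuran ring B is cut to an aryl diazoacetate whose ortho oxygen carries the ring C benzyl group; the aryl–C(N2) and ArO–CH2 bonds are cut to 4-bromo-2-iodo-6-methoxyphenol, ethyl diazoacetate and MOM-protected syringyl alcohol.
- Forward: iodination of 4-bromoguaiacol, Mitsunobu ether formation, Pd-catalysed attachment of the diazoacetate, closure of ring B by carbene C–H insertion, epimerisation, Heck chain extension, MOM removal, reduction of both esters.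
- Enabling feature: C2 is a benzylic carbon bound to the ring oxygen O1, so in the open ether its C–H bonds are hydridic and doubly activated. C3 lies between ring A (donor) and a carbon that can be an ester (acceptor), so C3 can be a donor/acceptor carbene held five atoms (C3–C3a–C7a–O1–C2) from that C–H.
- Stereochemistry: C2 (R) from the chiral dirhodium carboxylate in the insertion, which should give the cis ester; C3 from thermodynamic epimerisation to the trans ester; the E alkene from the Heck reaction.

Key step: step 6

Assumption: the S-configured catalyst is taken to deliver the 2R cis product, by analogy with the closest benzyl ether substrates of this catalyst family. If the sense proves opposite, Rh2(R-PTTL)4 is used with no other change.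

**Step 1**
Reactants: 1 4-bromo-2-methoxyphenol
Product: 2 4-bromo-2-iodo-6-methoxyphenol
Conditions: N-iodosuccinimide, TsOH·H2O (cat.), MeCN, 0 °C → rt
Reagents that add atoms: N-iodosuccinimide, O=C1CCC(=O)N1I
Why: Electrophilic aromatic iodination, in which the hydroxyl group is the strongest director and its para position is blocked by bromine, so iodine should enter the one free ortho position.

**Step 2**
Reactants: 3 syringaldehyde (4-hydroxy-3,5-dimethoxybenzaldehyde)
Product: 4 3,5-dimethoxy-4-(methoxymethoxy)benzaldehyde
Conditions: MOMCl, i-Pr2NEt, CH2Cl2, 0 °C → rt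
Reagents that add atoms: chloromethyl methyl ether, COCCl
Why: O-alkylation of the phenol with the chloromethyl ether (Williamson-type acetal formation) gives a MOM ether that tolerates hydride, the Mitsunobu reagents, the Pd and Rh steps and ethoxide.

**Step 3**
Reactants: 4 3,5-dimethoxy-4-(methoxymethoxy)benzaldehyde
Product: 5 [3,5-dimethoxy-4-(methoxymethoxy)phenyl]methanol
Conditions: NaBH4, MeOH, 0 °C
Reagents that add atoms: none
Why: Borohydride reduction of an aryl aldehyde to the benzylic alcohol leaves the acetal and the aryl ethers untouched.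

**Step 4**
Reactants: 2 4-bromo-2-iodo-6-methoxyphenol; 5 [3,5-dimethoxy-4-(methoxymethoxy)phenyl]methanol
Product: 6 5-bromo-1-iodo-3-methoxy-2-{[3,5-dimethoxy-4-(methoxymethoxy)phenyl]methoxy}benzene
Conditions: PPh3, diisopropyl azodicarboxylate, THF, 0 °C → rt
Reagents that add atoms: none
Why: Mitsunobu etherification, in which the acidic dihalophenol is alkylated by the activated primary benzylic alcohol under neutral conditions that spare both aryl halides and the MOM group.

**Step 5**
Reactants: 6 5-bromo-1-iodo-3-methoxy-2-{[3,5-dimethoxy-4-(methoxymethoxy)phenyl]methoxy}benzene; 7 ethyl diazoacetate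
Product: 8 ethyl 2-(5-bromo-2-{[3,5-dimethoxy-4-(methoxymethoxy)phenyl]methoxy}-3-methoxyphenyl)-2-diazoacetate
Conditions: Pd(PPh3)4 (cat.), Ag2CO3, Et3N, toluene, rt
Reagents that add atoms: none
Why: Palladium-catalysed cross-coupling of an aryl iodide with a diazoacetate with retention of the diazo group, in which zerovalent palladium inserts into the carbon–iodine bond far faster than into the carbon–bromine bond at room temperature and Ag2CO3 takes up the iodide.

**Step 6**
Reactants: 8 ethyl 2-(5-bromo-2-{[3,5-dimethoxy-4-(methoxymethoxy)phenyl]methoxy}-3-methoxyphenyl)-2-diazoacetate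
Product: 9 ethyl (2R,3S)-5-bromo-2-[3,5-dimethoxy-4-(methoxymethoxy)phenyl]-7-methoxy-2,3-dihydro-1-benzofuran-3-carboxylate (cis)
Conditions: Rh2(S-PTTL)4 (dirhodium tetrakis[N-phthaloyl-(S)-tert-leucinate], 1 mol %), toluene, −78 → −40 °C, slow addition of 8
Reagents that add atoms: none
Why: The dirhodium carboxylate extrudes N2 from 8 to give a donor/acceptor rhodium carbenoid (ring A as donor, the ester as acceptor), whose electrophilic carbon takes the benzylic, oxygen-bound C–H of the ring C methylene in a concerted, asynchronous, hydride-transfer-like insertion that forms the C3–C2 bond. The closest known reaction type is the enantioselective intramolecular 1,5 C–H insertion of ortho-benzyloxy aryldiazoacetates under chiral dirhodium tetracarboxylates of the N-phthaloyl amino acid family, which gives cis-2-aryl-2,3-dihydrobenzofuran-3-carboxylates. Ring B closes by 1,5-insertion through a five-membered transition state made of the carbene carbon, C3a, C7a, O1 and the benzylic carbon, the only position from which such a transition state can be reached. C2 is set by the chiral carboxylate ligands, which distinguish the two enantiotopic benzylic hydrogens, and C3 is set cis to C2 by the insertion geometry; the cis relationship is corrected in step 7. The step needs insertion to beat carbene dimerisation, attack on the acetal C–H bonds of the MOM group and addition to the aromatic rings; this is secured by the doubly activated C–H bond (benzylic and next to oxygen, with a para alkoxy group) held close to the carbene, by the tempered reactivity of the donor/acceptor carbenoid, and by low temperature and slow addition.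

**Step 7**
Reactants: 9 ethyl (2R,3S)-5-bromo-2-[3,5-dimethoxy-4-(methoxymethoxy)phenyl]-7-methoxy-2,3-dihydro-1-benzofuran-3-carboxylate (cis)
Product: 10 ethyl (2R,3R)-5-bromo-2-[3,5-dimethoxy-4-(methoxymethoxy)phenyl]-7-methoxy-2,3-dihydro-1-benzofuran-3-carboxylate (trans)
Conditions: NaOEt (cat.), EtOH/THF, 0 °C → rt
Reagents that add atoms: none
Why: Base-mediated epimerisation through the ester enolate at C3 should give the thermodynamically favoured trans isomer, while C2 is not acidic and keeps its configuration, ethoxide matches the ester, and β-elimination of the ring oxygen is disfavoured because the C2–O1 bond lies near the nodal plane of the enolate (the reverse of a 5-endo-trig closure).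

**Step 8**
Reactants: 10 ethyl (2R,3R)-5-bromo-2-[3,5-dimethoxy-4-(methoxymethoxy)phenyl]-7-methoxy-2,3-dihydro-1-benzofuran-3-carboxylate (trans); 11 ethyl acrylate
Product: 12 ethyl (2R,3R)-2-[3,5-dimethoxy-4-(methoxymethoxy)phenyl]-5-[(E)-3-ethoxy-3-oxoprop-1-en-1-yl]-7-methoxy-2,3-dihydro-1-benzofuran-3-carboxylate
Conditions: Pd2(dba)3 (cat.), [HP(t-Bu)3]BF4 (cat.), Cy2NMe, 1,4-dioxane, rt → 50 °C
Reagents that add atoms: none
Why: Mizoroki–Heck reaction, in which oxidative addition of zerovalent palladium bearing the bulky electron-rich phosphine to the aryl bromide, syn carbopalladation of the acrylate and syn β-hydride elimination should give the E cinnamate at a temperature that spares C3.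

**Step 9**
Reactants: 12 ethyl (2R,3R)-2-[3,5-dimethoxy-4-(methoxymethoxy)phenyl]-5-[(E)-3-ethoxy-3-oxoprop-1-en-1-yl]-7-methoxy-2,3-dihydro-1-benzofuran-3-carboxylate
Product: 13 ethyl (2R,3R)-5-[(E)-3-ethoxy-3-oxoprop-1-en-1-yl]-2-(4-hydroxy-3,5-dimethoxyphenyl)-7-methoxy-2,3-dihydro-1-benzofuran-3-carboxylate
Conditions: 2 M aq. HCl, EtOH/THF, 40 °C
Reagents that add atoms: none
Why: Acid-catalysed acetal hydrolysis removes the aryl MOM ether under conditions too mild to ionise the C2–O1 bond, whose benzylic cation is poorly stabilised by the twisted para oxygen and two meta methoxy groups, and ethanol keeps ester exchange degenerate.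

**Step 10**
Reactants: 13 ethyl (2R,3R)-5-[(E)-3-ethoxy-3-oxoprop-1-en-1-yl]-2-(4-hydroxy-3,5-dimethoxyphenyl)-7-methoxy-2,3-dihydro-1-benzofuran-3-carboxylate
Product: 14 4-[(2R,3S)-3-(hydroxymethyl)-5-[(E)-3-hydroxyprop-1-en-1-yl]-7-methoxy-2,3-dihydro-1-benzofuran-2-yl]-2,6-dimethoxyphenol (target)
Conditions: i-Bu2AlH (excess), toluene/THF, −78 → 0 °C; aq. KNaC4H4O6 work-up
Reagents that add atoms: none
Why: Aluminium hydride 1,2-reduction of both esters (saturated ester to primary alcohol, enoate to allylic alcohol) after the phenol has been taken up as its aluminium phenoxide should leave both stereocentres untouched, the C3 descriptor changing from R to S only because the substituent priorities change.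

**Compound list**

1 | 4-bromo-2-methoxyphenol | COc1cc(Br)ccc1O | starting material
2 | 4-bromo-2-iodo-6-methoxyphenol | COc1cc(Br)cc(I)c1O | intermediate
3 | syringaldehyde (4-hydroxy-3,5-dimethoxybenzaldehyde) | COc1cc(C=O)cc(OC)c1O | starting material
4 | 3,5-dimethoxy-4-(methoxymethoxy)benzaldehyde | COCOc1c(OC)cc(C=O)cc1OC | intermediate
5 | [3,5-dimethoxy-4-(methoxymethoxy)phenyl]methanol | COCOc1c(OC)cc(CO)cc1OC | intermediate
6 | 5-bromo-1-iodo-3-methoxy-2-{[3,5-dimethoxy-4-(methoxymethoxy)phenyl]methoxy}benzene | COCOc1c(OC)cc(COc2c(I)cc(Br)cc2OC)cc1OC | intermediate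
7 | ethyl diazoacetate | CCOC(=O)C=[N+]=[N-] | starting material
8 | ethyl 2-(5-bromo-2-{[3,5-dimethoxy-4-(methoxymethoxy)phenyl]methoxy}-3-methoxyphenyl)-2-diazoacetate | CCOC(=O)C(=[N+]=[N-])c1cc(Br)cc(OC)c1OCc1cc(OC)c(OCOC)c(OC)c1 | intermediate
9 | ethyl (2R,3S)-5-bromo-2-[3,5-dimethoxy-4-(methoxymethoxy)phenyl]-7-methoxy-2,3-dihydro-1-benzofuran-3-carboxylate (cis) | COc1cc([C@@H]2Oc3c(OC)cc(Br)cc3[C@@H]2C(=O)OCC)cc(OC)c1OCOC | intermediate
10 | ethyl (2R,3R)-5-bromo-2-[3,5-dimethoxy-4-(methoxymethoxy)phenyl]-7-methoxy-2,3-dihydro-1-benzofuran-3-carboxylate (trans) | COc1cc([C@@H]2Oc3c(OC)cc(Br)cc3[C@H]2C(=O)OCC)cc(OC)c1OCOC | intermediate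
11 | ethyl acrylate | C=CC(=O)OCC | starting material
12 | ethyl (2R,3R)-2-[3,5-dimethoxy-4-(methoxymethoxy)phenyl]-5-[(E)-3-ethoxy-3-oxoprop-1-en-1-yl]-7-methoxy-2,3-dihydro-1-benzofuran-3-carboxylate | COc1cc([C@@H]2Oc3c(OC)cc(/C=C/C(=O)OCC)cc3[C@H]2C(=O)OCC)cc(OC)c1OCOC | intermediate
13 | ethyl (2R,3R)-5-[(E)-3-ethoxy-3-oxoprop-1-en-1-yl]-2-(4-hydroxy-3,5-dimethoxyphenyl)-7-methoxy-2,3-dihydro-1-benzofuran-3-carboxylate | COc1cc([C@@H]2Oc3c(OC)cc(/C=C/C(=O)OCC)cc3[C@H]2C(=O)OCC)cc(OC)c1O | intermediate
14 | 4-[(2R,3S)-3-(hydroxymethyl)-5-[(E)-3-hydroxyprop-1-en-1-yl]-7-methoxy-2,3-dihydro-1-benzofuran-2-yl]-2,6-dimethoxyphenol | COc1cc([C@@H]2Oc3c(OC)cc(/C=C/CO)cc3[C@H]2CO)cc(OC)c1O | target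

**Step count**

Total steps: 10. Longest linear sequence: 9 steps (3 → 4 → 5 → 6 → 8 → 9 → 10 → 12 → 13 → 14).

**Steps most likely to fail**

Step 6. The chiral catalyst may not distinguish the two enantiotopic benzylic hydrogens well enough, since the ethyl ester and the methoxy group flanking the ether oxygen lie outside the closest examples, and carbene dimerisation may compete. The fallback sets out from 8 and comes back at 10, with stereocontrol by resolution. Decomposition of 8 with the achiral catalyst Rh2(OAc)4 in CH2Cl2 should give the racemic insertion product, that is 9 together with its mirror image, ethyl (2S,3R)-5-bromo-2-[3,5-dimethoxy-4-(methoxymethoxy)phenyl]-7-methoxy-2,3-dihydro-1-benzofuran-3-carboxylate F1. NaOEt in EtOH should then equilibrate both to the trans series, 10 together with its mirror image, ethyl (2S,3S)-5-bromo-2-[3,5-dimethoxy-4-(methoxymethoxy)phenyl]-7-methoxy-2,3-dihydro-1-benzofuran-3-carboxylate F2. Preparative chromatography on a chiral stationary phase (amylose tris(3,5-dimethylphenylcarbamate)) separates 10 from F2, and 10 re-enters at step 8.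

Step 5. Oxidative addition and coupling at the hindered, electron-rich aryl iodide may be slow, so that palladium-mediated loss of N2 from the diazo ester and carbene dimerisation outrun the cross-coupling. The fallback sets out from 6 and comes back at 8, introducing the acetate carbon first and the diazo group afterwards. Negishi-type coupling of 6 with the Reformatsky reagent BrZnCH2CO2Et (Pd(PPh3)4, THF, 50 °C), selective for the carbon–iodine bond, should give ethyl 2-(5-bromo-2-{[3,5-dimethoxy-4-(methoxymethoxy)phenyl]methoxy}-3-methoxyphenyl)acetate F3. Regitz diazo transfer with 4-acetamidobenzenesulfonyl azide and DBU in MeCN then gives 8.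

Step 8. Oxidative addition at the electron-rich aryl bromide may be slow, so that prolonged warming with amine base erodes the configuration at C3 or reductive loss of bromine competes. The fallback sets out from 10 and comes back at 12, replacing carbopalladation of an alkene by transmetallation of a preformed vinyl unit. Suzuki–Miyaura coupling of 10 with commercial ethyl (E)-3-(4,4,5,5-tetramethyl-1,3,2-dioxaborolan-2-yl)acrylate (Pd(dppf)Cl2, K3PO4, 1,4-dioxane/H2O, 60 °C) should give 12 directly with the E geometry carried by the boronate. This fallback makes no compound outside the list (F0).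

**Further compounds**

F1 | step 6 | ethyl (2S,3R)-5-bromo-2-[3,5-dimethoxy-4-(methoxymethoxy)phenyl]-7-methoxy-2,3-dihydro-1-benzofuran-3-carboxylate | COc1cc([C@H]2Oc3c(OC)cc(Br)cc3[C@H]2C(=O)OCC)cc(OC)c1OCOC
F2 | step 6 | ethyl (2S,3S)-5-bromo-2-[3,5-dimethoxy-4-(methoxymethoxy)phenyl]-7-methoxy-2,3-dihydro-1-benzofuran-3-carboxylate | COc1cc([C@H]2Oc3c(OC)cc(Br)cc3[C@@H]2C(=O)OCC)cc(OC)c1OCOC
F3 | step 5 | ethyl 2-(5-bromo-2-{[3,5-dimethoxy-4-(methoxymethoxy)phenyl]methoxy}-3-methoxyphenyl)acetate | CCOC(=O)Cc1cc(Br)cc(OC)c1OCc1cc(OC)c(OCOC)c(OC)c1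
F0 | step 8 | none | none
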